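**Retrosynthetic overview**
1. Kimcuongin ⇒ E1cB elimination of the activated tertiary alcohol in the aldol ArCO-CH(O-senecioyl)-C(OH)Me2. Here Ar = 7-methoxycoumarin-8-yl and the side chain is numbered C1' (ketone carbon), C2', C3'.
2. Key C2'-C3' disconnection: intermolecular Mukaiyama aldol addition of the silyl enol ether of ArCO-CH2-O-senecioyl to acetone.
3. ArCO-CH2-O-senecioyl ⇒ SN2 of the carboxylate of 3-methylbut-2-enoic (senecioic) acid on ArCO-CH2Br ⇒ 8-acetyl-7-methoxycoumarin.
4. 8-Acetyl-7-methoxycoumarin ⇒ O-methylation and Fries rearrangement ⇒ 7-acetoxycoumarin ⇒ umbelliferone + acetic anhydride.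
5. Ring order: no ring is built. Benzene ring A and pyranone ring B both come ready-made in umbelliferone.

Assumption: the target SMILES has no stereocentre and no E/Z element (C3' carries two methyl groups). The target is therefore achiral, and the racemic intermediates 12 and 13 need no resolution.

**Route**

Step 1
Reactants: 1 umbelliferone (7-hydroxycoumarin); 2 acetic anhydride
Product: 3 7-acetoxycoumarin
Conditions: pyridine, rt, 3 h
Reagents that add atoms: none
Why: Pyridine-promoted O-acetylation (nucleophilic acyl substitution) of the only hydroxyl group is essentially quantitative and sets up the Fries rearrangement, with no stereocentre formed.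

Step 2
Reactants: 3 7-acetoxycoumarin
Product: 4 8-acetyl-7-hydroxycoumarin
Conditions: AlCl3 (3 equiv), neat melt, 125 → 165 °C, 2 h; then ice, aq HCl; recrystallise (EtOH)
Reagents that add atoms: none
Why: In this Fries rearrangement AlCl3 frees an acylium ion that re-enters at high temperature ortho to the phenolate at C8, the most activated position of a 7-oxygenated coumarin, where the product is held as a six-membered aluminium chelate, and the minor C6 isomer is removed by recrystallisation.

Step 3
Reactants: 4 8-acetyl-7-hydroxycoumarin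
Product: 5 8-acetyl-7-methoxycoumarin
Conditions: MeI (1.5 equiv), K2CO3 (2 equiv), DMF, 40 °C, 6 h
Reagents that add atoms: iodomethane, CI
Why: Williamson ether synthesis (SN2 on MeI) of the acidic, hydrogen-bonded phenol runs cleanly in a dipolar aprotic solvent, and the weak base leaves the methyl ketone and the lactone untouched.

Step 4
Reactants: 5 8-acetyl-7-methoxycoumarin
Product: 6 7-methoxy-8-[1-(trimethylsilyloxy)ethenyl]coumarin
Conditions: TMSOTf (1.3 equiv), Et3N (2 equiv), CH2Cl2, 0 °C, 1 h; cold aq NaHCO3 wash, used crude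
Reagents that add atoms: trimethylsilyl trifluoromethanesulfonate, C[Si](C)(C)OS(=O)(=O)C(F)(F)F
Why: Soft enolisation (O-silylation by TMSOTf, then deprotonation of the only enolisable position by Et3N) gives a single silyl enol ether without any nucleophilic base that could open the lactone.

Step 5
Reactants: 6 7-methoxy-8-[1-(trimethylsilyloxy)ethenyl]coumarin
Product: 7 8-(2-bromoacetyl)-7-methoxycoumarin
Conditions: NBS (1.05 equiv), THF, −78 → 0 °C, 1 h; H2O work-up
Reagents that add atoms: N-bromosuccinimide, O=C1CCC(=O)N1Br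
Why: In this electrophilic α-bromination of a silyl enol ether the enol ether is by far the most electron-rich π-system, so one bromine goes to the terminal carbon at low temperature without attack at C3 or C6 of the coumarin.

Step 6
Reactants: 7 8-(2-bromoacetyl)-7-methoxycoumarin; 8 3-methylbut-2-enoic acid (senecioic acid)
Product: 9 2-(7-methoxy-2-oxo-2H-chromen-8-yl)-2-oxoethyl 3-methylbut-2-enoate
Conditions: K2CO3 (1.2 equiv), DMF, rt, 4 h
Reagents that add atoms: none
Why: SN2 displacement of a carbonyl-activated primary bromide by a carboxylate (phenacyl ester formation) is fast at room temperature and introduces the senecioyl group without an acid chloride, so the double bond cannot deconjugate.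

Step 7
Reactants: 9 2-(7-methoxy-2-oxo-2H-chromen-8-yl)-2-oxoethyl 3-methylbut-2-enoate
Product: 10 (Z)-2-(7-methoxy-2-oxo-2H-chromen-8-yl)-2-(trimethylsilyloxy)ethenyl 3-methylbut-2-enoate
Conditions: TMSOTf (1.15 equiv), Et3N (1.6 equiv), CH2Cl2, 0 °C, 1 h; cold aq NaHCO3 wash, used crude
Reagents that add atoms: trimethylsilyl trifluoromethanesulfonate, C[Si](C)(C)OS(=O)(=O)C(F)(F)F
Why: Soft enolisation again, in which the ketone α-CH2 (acidified by the acyloxy group) is silylated far faster than the ester, giving mainly the Z enol ether with the acyloxy group turned away from the bulky aryl group, a geometry that has no consequence later.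

Step 8
Reactants: 10 (Z)-2-(7-methoxy-2-oxo-2H-chromen-8-yl)-2-(trimethylsilyloxy)ethenyl 3-methylbut-2-enoate; 11 acetone
Product: 12 rac-3-hydroxy-1-(7-methoxy-2-oxo-2H-chromen-8-yl)-3-methyl-1-oxobutan-2-yl 3-methylbut-2-enoate
Conditions: TiCl4 (2.2 equiv), 11 (3 equiv), CH2Cl2, −78 → −40 °C, 2 h; then H2O
Reagents that add atoms: none
Why: In this Mukaiyama aldol addition TiCl4-activated acetone is attacked by the enol carbon of 10, forging the C2'-C3' bond as a titanium chelate that neither reverts nor shifts its acyl group, and the new C2' stereocentre forms racemic, which is harmless because it becomes sp2 in step 10.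

Step 9
Reactants: 12 rac-3-hydroxy-1-(7-methoxy-2-oxo-2H-chromen-8-yl)-3-methyl-1-oxobutan-2-yl 3-methylbut-2-enoate
Product: 13 rac-1-(7-methoxy-2-oxo-2H-chromen-8-yl)-3-methyl-1-oxo-3-(trifluoroacetoxy)butan-2-yl 3-methylbut-2-enoate
Conditions: (CF3CO)2O (1.5 equiv), pyridine (3 equiv), CH2Cl2, 0 °C, 1 h; cold aq NaHCO3 wash, used crude
Reagents that add atoms: trifluoroacetic anhydride, O=C(OC(=O)C(F)(F)F)C(F)(F)F
Why: O-Acylation with this small, very reactive anhydride esterifies even the hindered tertiary alcohol under weakly basic conditions where no alkoxide forms, so the senecioyl group does not migrate, the hydroxyl becomes a good leaving group and C2' stays racemic.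

Step 10
Reactants: 13 rac-1-(7-methoxy-2-oxo-2H-chromen-8-yl)-3-methyl-1-oxo-3-(trifluoroacetoxy)butan-2-yl 3-methylbut-2-enoate
Product: 14 kimcuongin, 1-(7-methoxy-2-oxo-2H-chromen-8-yl)-3-methyl-1-oxobut-2-en-2-yl 3-methylbut-2-enoate
Conditions: DBU (1.5 equiv), CH2Cl2, 0 °C → rt, 1 h
Reagents that add atoms: none
Why: In this E1cB elimination DBU removes the most acidic proton (C2'-H, flanked by ketone and acyloxy group) and the enolate expels trifluoroacetate from C3', which places the double bond only in conjugation, erases the sole stereocentre and raises no E/Z question because C3' carries two methyl groups.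

**Compound list**
1 | umbelliferone (7-hydroxy-2H-chromen-2-one) | Oc1ccc2ccc(=O)oc2c1 | starting material
2 | acetic anhydride | CC(=O)OC(C)=O | starting material
3 | 7-acetoxycoumarin (2-oxo-2H-chromen-7-yl acetate) | CC(=O)Oc1ccc2ccc(=O)oc2c1 | intermediate
4 | 8-acetyl-7-hydroxycoumarin | Oc1ccc2ccc(=O)oc2c1C(C)=O | intermediate
5 | 8-acetyl-7-methoxycoumarin | COc1ccc2ccc(=O)oc2c1C(C)=O | intermediate
6 | 7-methoxy-8-[1-(trimethylsilyloxy)ethenyl]coumarin | COc1ccc2ccc(=O)oc2c1C(=C)O[Si](C)(C)C | intermediate
7 | 8-(2-bromoacetyl)-7-methoxycoumarin | COc1ccc2ccc(=O)oc2c1C(=O)CBr | intermediate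
8 | 3-methylbut-2-enoic acid (senecioic acid) | CC(C)=CC(=O)O | starting material
9 | 2-(7-methoxy-2-oxo-2H-chromen-8-yl)-2-oxoethyl 3-methylbut-2-enoate | COc1ccc2ccc(=O)oc2c1C(=O)COC(=O)C=C(C)C | intermediate
10 | (Z)-2-(7-methoxy-2-oxo-2H-chromen-8-yl)-2-(trimethylsilyloxy)ethenyl 3-methylbut-2-enoate | COc1ccc2ccc(=O)oc2c1/C(O[Si](C)(C)C)=C/OC(=O)C=C(C)C | intermediate
11 | acetone | CC(C)=O | starting material
12 | rac-3-hydroxy-1-(7-methoxy-2-oxo-2H-chromen-8-yl)-3-methyl-1-oxobutan-2-yl 3-methylbut-2-enoate (racemic at C2') | COc1ccc2ccc(=O)oc2c1C(=O)C(OC(=O)C=C(C)C)C(C)(C)O | intermediate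
13 | rac-1-(7-methoxy-2-oxo-2H-chromen-8-yl)-3-methyl-1-oxo-3-(trifluoroacetoxy)butan-2-yl 3-methylbut-2-enoate (racemic at C2') | COc1ccc2ccc(=O)oc2c1C(=O)C(OC(=O)C=C(C)C)C(C)(C)OC(=O)C(F)(F)F | intermediate
14 | kimcuongin, 1-(7-methoxy-2-oxo-2H-chromen-8-yl)-3-methyl-1-oxobut-2-en-2-yl 3-methylbut-2-enoate (achiral) | COc1ccc2ccc(=O)oc2c1C(=O)C(OC(=O)C=C(C)C)=C(C)C | target

**Total step count:** 10. **Longest linear sequence:** 10 steps (1 → 14).

**Steps most likely to fail**

Step 8 carries the most risk. The acyloxy group and the di-ortho-substituted aryl group lower the nucleophilicity of 10, and acetone is a sluggish acceptor. The fallback sets out from 6 and comes back at 12, making the same aldol bond before the C2' oxygen is in place. Enol ether 6 and acetone 11 with TiCl4 in CH2Cl2 give 8-(3-hydroxy-3-methylbutanoyl)-7-methoxycoumarin F1. Catalytic p-toluenesulfonic acid in warm toluene dehydrates this to 8-(3-methylbut-2-enoyl)-7-methoxycoumarin F2. Catalytic OsO4 with N-methylmorpholine N-oxide and citric acid then dihydroxylates the trisubstituted enone alkene, which reacts faster than the quasi-aromatic pyranone C3=C4 bond, to give rac-8-(2,3-dihydroxy-3-methylbutanoyl)-7-methoxycoumarin F3. Steglich esterification with acid 8 (N,N'-dicyclohexylcarbodiimide, catalytic 4-dimethylaminopyridine, CH2Cl2) acylates only the secondary hydroxyl and delivers 12.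

Step 9 is the next risk. The tertiary hydroxyl is crowded and sits next to an ester that could migrate, and 13 may be too labile to handle. The fallback sets out from 12 and comes back at 14, bypassing 13. It removes water away from the carbonyl first and moves the double bond afterwards. SOCl2 in pyridine at 0 °C eliminates the chlorosulfite mainly toward a methyl group. This gives rac-1-(7-methoxy-2-oxo-2H-chromen-8-yl)-3-methyl-1-oxobut-3-en-2-yl 3-methylbut-2-enoate F4, together with some 14. Treating the mixture with catalytic DBU in CH2Cl2 deprotonates the doubly activated C2'-H, and reprotonation of the dienolate at the terminal CH2 shifts the alkene into conjugation, so everything converges on 14.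

Step 2 is the third risk. The hot AlCl3 melt gives variable yields and some 6-acetyl isomer. The fallback sets out from 1 and comes back at 5, building the acetyl group from a C8 aldehyde. Duff formylation of 1 (hexamethylenetetramine, CF3CO2H, reflux, then aq HCl) gives 7-hydroxy-2-oxo-2H-chromene-8-carbaldehyde F5. MeI and K2CO3 in DMF give 7-methoxy-2-oxo-2H-chromene-8-carbaldehyde F6. The aldehyde-selective reagent MeTi(OiPr)3 in THF at −40 → 0 °C adds methyl without touching the lactone and gives rac-8-(1-hydroxyethyl)-7-methoxycoumarin F7. Dess-Martin periodinane in CH2Cl2 oxidises this to 5.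

**Further compounds**
F1 | step 8 | 8-(3-hydroxy-3-methylbutanoyl)-7-methoxycoumarin | COc1ccc2ccc(=O)oc2c1C(=O)CC(C)(C)O
F2 | step 8 | 8-(3-methylbut-2-enoyl)-7-methoxycoumarin | COc1ccc2ccc(=O)oc2c1C(=O)C=C(C)C
F3 | step 8 | rac-8-(2,3-dihydroxy-3-methylbutanoyl)-7-methoxycoumarin | COc1ccc2ccc(=O)oc2c1C(=O)C(O)C(C)(C)O
F4 | step 9 | rac-1-(7-methoxy-2-oxo-2H-chromen-8-yl)-3-methyl-1-oxobut-3-en-2-yl 3-methylbut-2-enoate | COc1ccc2ccc(=O)oc2c1C(=O)C(OC(=O)C=C(C)C)C(C)=C
F5 | step 2 | 7-hydroxy-2-oxo-2H-chromene-8-carbaldehyde | Oc1ccc2ccc(=O)oc2c1C=O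
F6 | step 2 | 7-methoxy-2-oxo-2H-chromene-8-carbaldehyde | COc1ccc2ccc(=O)oc2c1C=O
F7 | step 2 | rac-8-(1-hydroxyethyl)-7-methoxycoumarin | COc1ccc2ccc(=O)oc2c1C(C)O
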